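At early times the substrate falls alike in the noon and autumn runs, though their charges of second nucleophile differ.

all flasks: substrate 0.35 M; first nucleophile 0.525 M

| run | second nucleophile | remark | time |
|---|---|---|---|
| noon | 0.088 M | run made earlier |  |
| autumn | 0.38 M | run made earlier |  |
| theta | 0.245 M |  | 20 min |
| epsilon | 0.0600 M |  | 10 min |

- noon (time / min: intermediate / %, target / %, substrate / %): 1.50: 2.5, 2.4, 88.8; 3.00: 2.9, 3.5, 78.3; 5.00: 5.5, 7.3, 67.3; 6.00: 7.7, 9.0, 61.1; 8.00: 9.2, 13.3, 53.7; 10.0: 12.6, 18.4, 45.1
- autumn (time / min: intermediate / %, target / %, substrate / %): 0.667: 0, 0.7, 95.7; 2.00: 1.2, 0, 84.7; 4.00: 0, 1.8, 73.5; 5.00: 0.1, 1.8, 66.9; 8.00: 0.5, 0, 53.3; 10.0: 1.8, 0.4, 45.4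

(readings scatter by 1 percentage point)



- which one finishes higher in amount of intermediate, in percent of the substrate charged ("neither" within 2 percentage points) (theta / epsilon / neither)
- amount of intermediate at the end, in percent of the substrate charged, theta
- amount of intermediate at the end, in percent of the substrate charged, epsilon

From noon I read a first-order constant of 0.0796 min⁻¹ for the substrate. In autumn, intermediate and target stay near the scatter while substrate goes, so the second nucleophile seems to take intermediate one for one into something unread. In noon the unread part at 10.0 min is 23.9% of the substrate charged, against a charge of second nucleophile equal to 25.1% of it.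

That gives the early end, and the late end is a subtraction. In epsilon, I reckon 54.9% of the substrate converted by 10 min, and the second nucleophile, limiting reagent of the capture, covers 17.1%, which leaves 37.8%. This difference, substrate converted less second nucleophile charged, both as shares of the substrate charged, is the overflow. In theta, 79.7% converted gives an overflow of 9.66%.

So I take intermediate to lie between zero and the overflow. To tighten this, I use noon, where intermediate's share of intermediate plus target reads 46.1% at 6.00 min and 40.6% at 10.0 min. Taking those two scattered readings as its ends, my bracket is 3.92% to 4.45% for theta and 15.3% to 17.4% for epsilon, so I expect epsilon to end higher.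

The forecast says epsilon, with 3.5% for theta and 14% for epsilon, and of theta it says “The scavenger is only just running out”. Both its numbers stand lower than my tightened bracket, but inside the wide one.

The flask gives epsilon, with 4.24% for theta and 16.7% for epsilon, inside my bracket and within the forecast's tolerance.

    substrate → intermediate (k = 0.00132 s⁻¹)
    first nucleophile + intermediate ⇌ target (K = 2.83 M⁻¹, k = 0.170 M⁻¹ s⁻¹)
    second nucleophile + intermediate → other capture product (k = 0.686 M⁻¹ s⁻¹)

The overflow of 37.8% in epsilon stands against 37.6% of intermediate plus target, and the 9.66% in theta against 10.1%; the rest went to other capture product. Epsilon ends above theta mainly because of its smaller charge of second nucleophile: with theta's charge and its own 10 min, epsilon ends at 1.26% instead of 16.7%. The neighbour with theta's recipe but 0.59 M of substrate has an overflow of 38.1%, and it holds 38.0% of intermediate plus target, of which intermediate is 17.8%.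

The runs are simulated on assumed constants; noise was put on by code.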